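**Strategy**

The quinone ring (C1 side chain, C2 H, C3 =O, C4 CH3, C5 OCH3, C6 =O) is cut at its two C=C bonds, C1–C2 and C4–C5. This leaves C1–C6–C5 as the α-carbon, ketone and γ-carbon of methyl 4-methoxyacetoacetate (a 1,3-bis-nucleophile whose ester carbon is the future vinyl carbon) and C2–C3–C4 as the three unsaturated carbons of but-3-yn-2-one (a 1,3-bis-electrophile whose CH3 is the ring methyl). One base-mediated [3+3] benzannulation (Michael addition, aldol condensation, aromatisation) makes both bonds and gives a salicylate carrying methyl, methoxy and side-chain anchor in their final positions. Vinyl triflate formation, an enantioselective NiCl2/CrCl2 coupling, angeloylation and a final phenol-to-para-quinone oxidation (adding the C3 oxygen) finish the route.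

Key step: step 1

Remark: the carbinol centre of the target is (S) (O > vinyl C > CH2 > H); the antipode of the ligand in step 6 is chosen for Re-face attack on aldehyde 10, and the configuration of 11 should be checked before step 7.

**Route**

Step 1
Reactants: 1 methyl 4-methoxy-3-oxobutanoate; 2 but-3-yn-2-one
Product: 4 methyl 2-hydroxy-3-methoxy-4-methylbenzoate, via ketovinylated keto ester 3 (not isolated)
Conditions: NaOMe, MeOH, 0 °C to 65 °C; then aq. HCl
Reagents that add atoms: none
Why: Base-mediated formal [3+3] benzannulation of the ketovinylation/cycloaromatisation type (β-keto ester plus ynone or β-chlorovinyl ketone to a 4-alkylsalicylate; the same Michael/aldol sense as the alkoxide route from β-keto esters and methyl vinyl ketone to 6-alkoxycarbonyl-3-methylcyclohex-2-enones): the sodium enolate of 1 adds through its central carbon to the alkyne terminus of 2 to give dienolate 3, whose methoxy-bearing γ-carbon then attacks the methyl ketone, and loss of water with tautomerisation gives the phenol. The ring closes by a 6-(enolendo)-exo-trig aldol addition (equivalently a 6π-electrocyclisation of the bis-enol), which needs the Z enone; E and Z forms should interconvert through the delocalised anion. No stereocentre is formed. The step needs regioselectivity at both ends and C- over O-cyclisation: only the doubly activated central carbon of 1 is deprotonated at the Michael stage and only the alkyne terminus of 2 is a conjugate acceptor, which fixes the CH–C(ester) bond; under alkoxide the keto ester ketone is masked as its enolate, so closure should run from the more acidic CH2OCH3 onto the methyl ketone and not from the acetyl CH3 onto the keto ester carbonyl. Lactonisation to a 2-pyranone is reversible in NaOMe/MeOH whereas aromatisation is not, which should funnel material to 4; any methanol adduct of 2 (4-methoxybut-3-en-2-one) is an equivalent ketovinylating agent.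

Step 2
Reactants: 4 methyl 2-hydroxy-3-methoxy-4-methylbenzoate
Product: 5 methyl 3-methoxy-2-(methoxymethoxy)-4-methylbenzoate
Conditions: NaH, MOMCl, DMF, 0 °C to rt
Reagents that add atoms: chloromethyl methyl ether, COCCl
Why: Williamson-type O-alkylation of the sodium phenoxide; the methoxymethyl acetal is chosen because it withstands the Grignard, amide-base and chromium steps and, unlike a silyl ether, cannot migrate to the neighbouring enolate oxygen in step 4.

Step 3
Reactants: 5 methyl 3-methoxy-2-(methoxymethoxy)-4-methylbenzoate
Product: 7 1-[3-methoxy-2-(methoxymethoxy)-4-methylphenyl]ethan-1-one, via Weinreb amide 6 (not isolated)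
Conditions: MeNH(OMe)·HCl, i-PrMgCl, THF, −20 °C; then MeMgBr, 0 °C; aq. NH4Cl
Reagents that add atoms: methylmagnesium bromide, C[Mg]Br; N,O-dimethylhydroxylamine hydrochloride, CNOC.Cl (atoms kept only in intermediate 6)
Why: One-pot Weinreb ketone synthesis: the magnesium amide of N,O-dimethylhydroxylamine converts the ester into amide 6, whose chelated tetrahedral adduct with MeMgBr collapses to the methyl ketone only on work-up, so over-addition is avoided.

Step 4
Reactants: 7 1-[3-methoxy-2-(methoxymethoxy)-4-methylphenyl]ethan-1-one
Product: 8 1-[3-methoxy-2-(methoxymethoxy)-4-methylphenyl]ethenyl trifluoromethanesulfonate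
Conditions: KN(SiMe3)2, PhNTf2, THF, −78 °C
Reagents that add atoms: N-phenylbis(trifluoromethanesulfonimide), O=S(=O)(N(c1ccccc1)S(=O)(=O)C(F)(F)F)C(F)(F)F
Why: Enol triflate formation: the ketone has a single enolisable position, so the potassium enolate is trapped on oxygen by PhNTf2 to give the 1-arylvinyl triflate.

Step 5
Reactants: 9 4-methylpent-3-en-1-ol
Product: 10 4-methylpent-3-enal
Conditions: Dess–Martin periodinane, CH2Cl2, 0 °C; solution used at once
Reagents that add atoms: none
Why: Dess–Martin oxidation under non-basic conditions should give the β,γ-unsaturated aldehyde without migration of the double bond into conjugation, and the volatile aldehyde is carried on as a solution.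

Step 6
Reactants: 8 1-[3-methoxy-2-(methoxymethoxy)-4-methylphenyl]ethenyl trifluoromethanesulfonate; 10 4-methylpent-3-enal
Product: 11 (3S)-2-[3-methoxy-2-(methoxymethoxy)-4-methylphenyl]-6-methylhepta-1,5-dien-3-ol
Conditions: CrCl2, NiCl2 (cat.), valinol-derived chiral oxazoline–sulfonamide ligand, Et3N, THF, rt
Reagents that add atoms: none
Why: Asymmetric Nozaki–Hiyama–Kishi coupling: zerovalent nickel inserts into the C–OTf bond, the alkenyl group passes to chromium, and the ligand-bound alkenylchromium species (trivalent chromium) adds to the Re face of the aldehyde, which sets the (S) carbinol centre under ligand control while the acetal, the trisubstituted alkene and the aryl ethers are left alone.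

Step 7
Reactants: 11 (3S)-2-[3-methoxy-2-(methoxymethoxy)-4-methylphenyl]-6-methylhepta-1,5-dien-3-ol; 12 (2Z)-2-methylbut-2-enoic acid (angelic acid)
Product: 14 (3S)-2-[3-methoxy-2-(methoxymethoxy)-4-methylphenyl]-6-methylhepta-1,5-dien-3-yl (2Z)-2-methylbut-2-enoate, via mixed anhydride 13 (not isolated)
Conditions: 2,4,6-Cl3C6H2COCl, Et3N, toluene, rt; then 11, toluene, 80 °C (no DMAP)
Reagents that add atoms: 2,4,6-trichlorobenzoyl chloride, O=C(Cl)c1c(Cl)cc(Cl)cc1Cl (atoms kept only in intermediate 13)
Why: Yamaguchi esterification through the mixed anhydride, run without DMAP so that the (Z)-2-methylbut-2-enoyl unit is not isomerised to the E (tigloyl) form; the C–O bond of the carbinol is not broken, so the (S) centre is retained.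

Step 8
Reactants: 14 (3S)-2-[3-methoxy-2-(methoxymethoxy)-4-methylphenyl]-6-methylhepta-1,5-dien-3-yl (2Z)-2-methylbut-2-enoate
Product: 15 (3S)-2-(2-hydroxy-3-methoxy-4-methylphenyl)-6-methylhepta-1,5-dien-3-yl (2Z)-2-methylbut-2-enoate
Conditions: NaHSO4·SiO2, CH2Cl2, rt
Reagents that add atoms: none
Why: Acetal hydrolysis on a mild heterogeneous Brønsted acid should cleave the phenolic methoxymethyl ether far faster than the acid can ionise the allylic ester or hydrate the alkenes.

Step 9
Reactants: 15 (3S)-2-(2-hydroxy-3-methoxy-4-methylphenyl)-6-methylhepta-1,5-dien-3-yl (2Z)-2-methylbut-2-enoate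
Product: 16 (3S)-2-(5-methoxy-4-methyl-3,6-dioxocyclohexa-1,4-dien-1-yl)-6-methylhepta-1,5-dien-3-yl (2Z)-2-methylbut-2-enoate (CNP0232608.2)
Conditions: ON(SO3K)2, KH2PO4, acetone/H2O, rt
Reagents that add atoms: potassium nitrosodisulfonate, [K+].[K+].[O]N(S(=O)(=O)[O-])S(=O)(=O)[O-]
Why: Teuber oxidation: the phenoxyl radical formed by the first equivalent of ON(SO3K)2 is trapped at the unsubstituted para carbon by a second equivalent, and loss of imidodisulfonate gives the para-quinone under buffered conditions that should leave the angelate, the stereocentre and both alkenes untouched.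

**Compound list**

1 | methyl 4-methoxy-3-oxobutanoate | COCC(=O)CC(=O)OC | starting material
2 | but-3-yn-2-one | CC(=O)C#C | starting material
3 | methyl (3Z)-2-(methoxyacetyl)-5-oxohex-3-enoate (present as its sodium dienolate; C2 racemic and labile) | COCC(=O)C(C(=O)OC)/C=C\C(C)=O | intermediate
4 | methyl 2-hydroxy-3-methoxy-4-methylbenzoate | COC(=O)c1ccc(C)c(OC)c1O | intermediate
5 | methyl 3-methoxy-2-(methoxymethoxy)-4-methylbenzoate | COCOc1c(C(=O)OC)ccc(C)c1OC | intermediate
6 | N,3-dimethoxy-2-(methoxymethoxy)-N,4-dimethylbenzamide | COCOc1c(C(=O)N(C)OC)ccc(C)c1OC | intermediate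
7 | 1-[3-methoxy-2-(methoxymethoxy)-4-methylphenyl]ethan-1-one | COCOc1c(C(C)=O)ccc(C)c1OC | intermediate
8 | 1-[3-methoxy-2-(methoxymethoxy)-4-methylphenyl]ethenyl trifluoromethanesulfonate | C=C(OS(=O)(=O)C(F)(F)F)c1ccc(C)c(OC)c1OCOC | intermediate
9 | 4-methylpent-3-en-1-ol | CC(C)=CCCO | starting material
10 | 4-methylpent-3-enal | CC(C)=CCC=O | intermediate
11 | (3S)-2-[3-methoxy-2-(methoxymethoxy)-4-methylphenyl]-6-methylhepta-1,5-dien-3-ol | C=C(c1ccc(C)c(OC)c1OCOC)[C@H](CC=C(C)C)O | intermediate
12 | (2Z)-2-methylbut-2-enoic acid (angelic acid) | C/C=C(/C)C(=O)O | starting material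
13 | (2Z)-2-methylbut-2-enoic 2,4,6-trichlorobenzoic anhydride | C/C=C(/C)C(=O)OC(=O)c1c(Cl)cc(Cl)cc1Cl | intermediate
14 | (3S)-2-[3-methoxy-2-(methoxymethoxy)-4-methylphenyl]-6-methylhepta-1,5-dien-3-yl (2Z)-2-methylbut-2-enoate | C=C(c1ccc(C)c(OC)c1OCOC)[C@H](CC=C(C)C)OC(=O)/C(C)=C\C | intermediate
15 | (3S)-2-(2-hydroxy-3-methoxy-4-methylphenyl)-6-methylhepta-1,5-dien-3-yl (2Z)-2-methylbut-2-enoate | C=C(c1ccc(C)c(OC)c1O)[C@H](CC=C(C)C)OC(=O)/C(C)=C\C | intermediate
16 | (3S)-2-(5-methoxy-4-methyl-3,6-dioxocyclohexa-1,4-dien-1-yl)-6-methylhepta-1,5-dien-3-yl (2Z)-2-methylbut-2-enoate | C=C(C1=CC(=O)C(C)=C(OC)C1=O)[C@H](CC=C(C)C)OC(=O)/C(C)=C\C | target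

**Step count and risks**

Total steps: 9. Longest linear sequence: 8 steps (1, 2, 3, 4, 6, 7, 8, 9); step 5 is a one-step side branch.

Steps most likely to fail:

Step 1. The risk is closure of intermediate 3 in the wrong sense (through the acetyl methyl group onto the keto ester carbonyl, or through oxygen), or loss of the ynone to oligomerisation before the enolate intercepts it. The fallback makes the same two ring bonds in the opposite order, with both termini differentiated by functional group; it sets out from 1 and comes back to the route at 4. The dianion of 1 (NaH, then n-BuLi, THF, 0 °C) is added through its γ-carbon to the ketone of commercial 4,4-dimethoxybutan-2-one at −78 °C, where the acetal is inert, to give methyl 5-hydroxy-4,7,7-trimethoxy-5-methyl-3-oxoheptanoate F1. Without purification, aqueous HCl in THF at 50 °C should unmask the aldehyde, which condenses with the active methylene (intramolecular Knoevenagel condensation), and two dehydrations aromatise the ring to 4.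

Step 6. The risk is insufficient facial selectivity when the alkenylchromium species adds to the unbranched aldehyde. The fallback replaces enantioselective C–C bond formation by enantioselective reduction; it sets out from 11 of insufficient enantiomeric purity (or racemic 11 from a ligand-free coupling) and comes back at 11. Dess–Martin oxidation gives 2-[3-methoxy-2-(methoxymethoxy)-4-methylphenyl]-6-methylhepta-1,5-dien-3-one F2. Corey–Bakshi–Shibata reduction with the (R)-2-methyl-oxazaborolidine and catecholborane in toluene at −78 °C, in which the branched 1-arylvinyl group acts as the large substituent and the CH2 group as the small one, should then deliver (S)-11.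

Step 7. The risk is isomerisation of the angeloyl unit to the tigloyl unit during activation, or sluggish acylation of the hindered secondary alcohol. The fallback builds the Z double bond on the ester instead of transferring it; it sets out from 11 and comes back at 14. DCC-mediated esterification with 2-[bis(2,2,2-trifluoroethoxy)phosphoryl]propanoic acid gives (3S)-2-[3-methoxy-2-(methoxymethoxy)-4-methylphenyl]-6-methylhepta-1,5-dien-3-yl 2-[bis(2,2,2-trifluoroethoxy)phosphoryl]propanoate F3 (mixture of epimers at the phosphonate carbon). Still–Gennari olefination with acetaldehyde (KN(SiMe3)2, 18-crown-6, THF, −78 °C) should then give the (Z)-2-methylbut-2-enoate 14.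

**Further compounds**

F1 | step 1 | methyl 5-hydroxy-4,7,7-trimethoxy-5-methyl-3-oxoheptanoate (mixture of diastereomers, racemic) | COC(=O)CC(=O)C(OC)C(C)(O)CC(OC)OC
F2 | step 6 | 2-[3-methoxy-2-(methoxymethoxy)-4-methylphenyl]-6-methylhepta-1,5-dien-3-one | C=C(c1ccc(C)c(OC)c1OCOC)C(=O)CC=C(C)C
F3 | step 7 | (3S)-2-[3-methoxy-2-(methoxymethoxy)-4-methylphenyl]-6-methylhepta-1,5-dien-3-yl 2-[bis(2,2,2-trifluoroethoxy)phosphoryl]propanoate | C=C(c1ccc(C)c(OC)c1OCOC)[C@H](CC=C(C)C)OC(=O)C(C)P(=O)(OCC(F)(F)F)OCC(F)(F)F
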